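In a one-step world the target goes on forming until a reagent runs low, but the violet flask has stood near 31.5% since about 15.0 min, which by balance leaves 68.5% of its starting material unused.

| flask | starting material | second substrate | capture agent | precatalyst | temperature | remark | time |
|---|---|---|---|---|---|---|---|
| violet | 0.53 M | 2 equiv | 0.0265 M | 0.1 mol% | 5 °C | the very flask that is asked about, followed so far |  |
| blue | 0.53 M | 1.3 equiv | 0.0265 M | 0.1 mol% | 0 °C | run made earlier |  |
| flask | 0.53 M | 2.00 equiv | 0.0265 M | 0.1 mol% | 5 °C |  | 1.0 h |

| run | time / min | target / % |
|---|---|---|
| violet | 8.00 | 29.2 |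
| violet | 15.0 | 30.8 |
| violet | 25.0 | 30.7 |
| violet | 30.0 | 31.2 |
| violet | 40.0 | 32.0 |
| violet | 50.0 | 32.8 |
| blue | 3.00 | 5.9 |
| blue | 8.00 | 17.7 |
| blue | 15.0 | 30.5 |
| blue | 25.0 | 34.0 |
| blue | 30.0 | 31.7 |
| blue | 40.0 | 34.5 |

(readings scatter by 1 percentage point)

- target, in percent of the starting material first charged, at 1.0 h
- the option that brings most further target ("none" if no option brings more than 2 percentage points) (spring / noon / winter / autumn / none)
- target present, with what was taken out counted in, in percent of the starting material first charged, after spring
- target present, with what was taken out counted in, in percent of the starting material first charged, after noon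

- spring: at 1.0 h raise the temperature by 15 K, then wait 1.0 h
- noon: at 1.0 h add precatalyst, 50.0% of the amount charged, then wait 1.0 h
- winter: change nothing and wait 1.0 h more
- autumn: at 1.0 h take out 90% of the target then present, then wait 1.0 h

- removed target is counted in
- additions bring no volume worth counting

I read a ladder of times from these runs, fastest first. The bottom rung is the catalyst's round: counting every catalyst charged, the first violet reading gives on average one target per catalyst in about

round = 0.0274 min

The next rung is the catalyst's working life, which by the readings ends in the violet flask at about 8.00 min to 15.0 min; the blue run, at 0 °C and with 1.3 equiv of second substrate, takes until about 25.0 min. The top rung is the hour, and I take the rise of 2 percentage points across the later violet readings as mostly scatter. So I expect about 31.5% at 1.0 h, since the working life ends well before the hour.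

I follow one catalyst molecule through its forks. In each round it either makes target or is lost, and I assume that, at fixed [second substrate] and temperature, the odds for target go with [starting material] over [capture agent]. The capture agent at 0.0265 M far exceeds the precatalyst charged at 5.30 × 10⁻⁴ M, so [capture agent] hardly moves and the loss is pseudo-first-order in catalyst. Each charge of catalyst then removes a fixed fraction of the remaining starting material, and I call the logarithm of that removal the bite of a charge:

bite = ln(1/(1 − plateau)) = 0.378

Heat, waiting and removing target all come at 1.0 h, later than the end of the working life, so I give them no gain. Adding 50.0% of the precatalyst charge gives a new bite in proportion: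

target after noon = 1 − (1 − plateau)·exp(−50.0%·bite) = 43.3%

That gain of 12 points makes noon my choice, above the margin of 2 points.

The forecast differs: 33.3% now, spring as best, 45% after spring and 39% after noon, on this ground: “the 5% capture agent runs out at about 30% yield”

The flask gives 32.0% at 1.0 h, 32.0% after spring and 44.1% after noon, so the best option is noon, with 12 points gained. At 1.00 h the trapped intermediate holds 100% of the catalyst charged, while 98.0% of the capture agent's own charge stands unused. With the bite of 0.378 I reckoned 43.3% after noon, and the flask gives 44.1%.

    precatalyst → free catalyst (k = 0.490 min⁻¹, Ea = 86.0 kJ mol⁻¹)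
    second substrate + free catalyst ⇌ catalyst intermediate B (K = 1.59 M⁻¹, k = 571 M⁻¹ min⁻¹, Ea = 38.0 kJ mol⁻¹, ΔH = −54.0 kJ mol⁻¹)
    catalyst intermediate B → free catalyst + second product (k = 94.7 min⁻¹, Ea = 57.0 kJ mol⁻¹)
    catalyst intermediate A → free catalyst + target (k = 142 min⁻¹, Ea = 65.0 kJ mol⁻¹)
    starting material + free catalyst ⇌ catalyst intermediate A (K = 230 M⁻¹, k = 4630 M⁻¹ min⁻¹, Ea = 36.0 kJ mol⁻¹, ΔH = 5.00 kJ mol⁻¹)
    catalyst intermediate B + capture agent → trapped intermediate (k = 162 M⁻¹ min⁻¹, Ea = 37.0 kJ mol⁻¹)
    (constants at 5 °C)

Take the same flask with capture agent at 0.0066 M: the bite grows by a factor of 4.02 to 1.52, which gives 78.1% of target. The computed flask gives 80.1%.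

The runs stem from a simulated flask with made-up constants; the scatter is artificial.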